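**Retrosynthetic overview**
1. The 13R tertiary carbinol is set last by a palladium-catalysed dynamic kinetic asymmetric hydrolysis of a 2-alkyl-2-vinyloxirane, made from the C13 aldehyde (vinyl addition, oxidation, sulfonium-ylide epoxidation); the 8(17)-methylene comes from Wittig methylenation of a C8 ketone.
2. Rings A and B are closed together by one intramolecular Diels–Alder reaction of trienoate 21 (bonds C3–C4 and C5–C10). The feature used: C4 (CH3, CO2Me) and C5 (H) are the two carbons of an E 2-methyl-2-enoate, and C10 with its C20 methyl is the substituted terminus of a C10=C1–C2=C3 diene joined to C5 by the C6–C9 tether.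
3. The diene comes from Stille vinylation of an E 2-methylvinyl iodide (Negishi methylalumination–iodination of a C10≡C1 alkyne); the enoate comes from cross-metathesis of a terminal alkene with methyl methacrylate, placed after the LiBH4 and Me3Al steps so that no ester meets those reagents.
4. C8 and C9 are set by an Evans syn aldol of the (R)-4-benzyloxazolidinone imide of 5-silyloxypentanoic acid with pent-4-enal.
5. Ring order: rings A and B simultaneously in step 11; no other ring is built.

Key step: step 11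

Remark on numbering: labdane numbering is used throughout (ring A = C1–C5, C10; ring B = C5–C10; C20 = methyl on C10; C17 = carbon on C8; side chain C11–C16 on C9), also for the open-chain precursors.
Assumption: the (S,S) enantiomer of the Trost naphthyl ligand is taken to give 13R in step 21, by analogy with 2-methyl-2-vinyloxirane; if a trial shows the opposite sense, the (R,R) ligand is used in the same step.

**Route**

Step 1
Reactants: 1 δ-valerolactone
Product: 4 5-(tert-butyldiphenylsilyloxy)pentanoic acid, via sodium 5-hydroxypentanoate 2 (not isolated), via tert-butyldiphenylsilyl 5-(tert-butyldiphenylsilyloxy)pentanoate 3 (not isolated)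
Conditions: NaOH (1.0 equiv), MeOH, 60 °C, evaporate; TBDPSCl (2.2 equiv), imidazole, DMF, rt; AcOH–THF–H2O, rt
Reagents that add atoms: sodium hydroxide, [Na+].[OH-]; tert-butyl(chloro)diphenylsilane, CC(C)(C)[Si](Cl)(c1ccccc1)c1ccccc1
Why: Hydroxide opens the lactone by acyl substitution, both the alcohol and the carboxylate are silylated, and only the labile silyl ester is solvolysed, leaving the primary TBDPS ether.

Step 2
Reactants: 4 5-(tert-butyldiphenylsilyloxy)pentanoic acid; 5 (R)-4-benzyl-2-oxazolidinone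
Product: 7 (R)-4-benzyl-3-[5-(tert-butyldiphenylsilyloxy)pentanoyl]oxazolidin-2-one, via the pivaloyl mixed anhydride 6 (not isolated)
Conditions: PivCl, Et3N, THF, −20 °C; then 5, LiCl, −20 °C → rt
Reagents that add atoms: pivaloyl chloride, CC(C)(C)C(Cl)=O (atoms present only in 6)
Why: N-Acylation through a mixed anhydride, in which the oxazolidinone (activated by LiCl/Et3N) attacks the unhindered acyl carbon and not the pivaloyl carbon.

Step 3
Reactants: 7 (R)-4-benzyl-3-[5-(tert-butyldiphenylsilyloxy)pentanoyl]oxazolidin-2-one; 8 pent-4-enal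
Product: 11 (R)-4-benzyl-3-[(2R,3S)-2-[3-(tert-butyldiphenylsilyloxy)propyl]-3-hydroxyhept-6-enoyl]oxazolidin-2-one, via the Z dibutylboron enolate 9 (not isolated), via the dibutylboron aldolate 10 (not isolated)
Conditions: Bu2BOTf, iPr2NEt, CH2Cl2, 0 °C; 8, −78 → 0 °C; pH 7 buffer, MeOH, 30% H2O2, 0 °C
Reagents that add atoms: dibutylboryl trifluoromethanesulfonate, CCCCB(CCCC)OS(=O)(=O)C(F)(F)F (atoms present only in 9 and 10)
Why: Evans syn aldol, in which the Z boron enolate reacts through a closed Zimmerman–Traxler chair on the enolate face opposite the benzyl group, setting C9 and C8 (2R,3S in the adduct) in a syn relationship.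

Step 4
Reactants: 11 the aldol adduct
Product: 12 (R)-4-benzyl-3-[(2R,3S)-3-(tert-butyldimethylsilyloxy)-2-[3-(tert-butyldiphenylsilyloxy)propyl]hept-6-enoyl]oxazolidin-2-one
Conditions: TBSOTf, 2,6-lutidine, CH2Cl2, −78 → 0 °C
Reagents that add atoms: tert-butyldimethylsilyl trifluoromethanesulfonate, CC(C)(C)[Si](C)(C)OS(=O)(=O)C(F)(F)F
Why: Silylation of the secondary alcohol with a silyl triflate and a hindered base, which blocks retro-aldol cleavage in the later steps and does not touch C8 or C9.

Step 5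
Reactants: 12 the silylated imide
Product: 13 (2S,3S)-3-(tert-butyldimethylsilyloxy)-2-[3-(tert-butyldiphenylsilyloxy)propyl]hept-6-en-1-ol
Conditions: LiBH4, MeOH (1 equiv), THF, 0 °C
Reagents that add atoms: none
Why: Reductive removal of the auxiliary, in which borohydride attacks the more electrophilic exocyclic imide carbonyl; no ester is present at this stage.

Step 6
Reactants: 13 the primary alcohol
Product: 14 (2R,3S)-3-(tert-butyldimethylsilyloxy)-2-[3-(tert-butyldiphenylsilyloxy)propyl]hept-6-enal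
Conditions: Dess–Martin periodinane, NaHCO3, CH2Cl2, 0 °C → rt
Reagents that add atoms: none
Why: Dess–Martin oxidation under buffered conditions, which should give the α-branched β-silyloxy aldehyde without epimerisation or elimination; it is used without storage.

Step 7
Reactants: 14 the aldehyde
Product: 15 tert-butyl{[(4S,5S)-5-(tert-butyldimethylsilyloxy)-4-ethynylnon-8-en-1-yl]oxy}diphenylsilane
Conditions: dimethyl (1-diazo-2-oxopropyl)phosphonate, K2CO3, MeOH, 0 °C → rt
Reagents that add atoms: dimethyl (1-diazo-2-oxopropyl)phosphonate, COP(=O)(OC)C(=[N+]=[N-])C(C)=O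
Why: Ohira–Bestmann (Seyferth–Gilbert) homologation, in which the diazomethylphosphonate anion formed in the flask adds to the aldehyde and the alkylidene carbene rearranges to the terminal alkyne (C10≡C1) under conditions mild enough to keep C9.

Step 8
Reactants: 15 the terminal alkyne
Product: 17 tert-butyl{[(4S,5S)-5-(tert-butyldimethylsilyloxy)-4-[(E)-1-iodoprop-1-en-2-yl]non-8-en-1-yl]oxy}diphenylsilane, via the E alkenyldimethylalane 16 (not isolated)
Conditions: Me3Al (3 equiv), Cp2ZrCl2 (0.3 equiv), CH2Cl2, 0 °C → rt; then I2, THF, −30 → 0 °C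
Reagents that add atoms: trimethylaluminium, C[Al](C)C; iodine, II
Why: Negishi zirconium-catalysed methylalumination adds CH3 (to C10) and Al (to C1) syn across the alkyne, and iodinolysis with retention gives the E iodide; the isolated terminal alkene reacts far more slowly.

Step 9
Reactants: 17 the vinyl iodide; 18 methyl methacrylate
Product: 19 methyl (2E,6S,7S,8E)-6-(tert-butyldimethylsilyloxy)-7-[3-(tert-butyldiphenylsilyloxy)propyl]-9-iodo-2,8-dimethylnona-2,8-dienoate
Conditions: 18 (10 equiv), second-generation Hoveyda–Grubbs catalyst RuCl2(H2IMes)(=CH-C6H4-2-OiPr) (5 mol %), CH2Cl2, 40 °C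
Reagents that add atoms: none
Why: Olefin cross-metathesis of the monosubstituted alkene with a methacrylate, which should give the thermodynamically preferred E trisubstituted enoate (CO2Me trans to C6); the trisubstituted vinyl iodide is inert to the ruthenium carbene.

Step 10
Reactants: 19 the iodo enoate; 20 tributyl(vinyl)stannane
Product: 21 methyl (2E,6S,7S,8E)-6-(tert-butyldimethylsilyloxy)-7-[3-(tert-butyldiphenylsilyloxy)propyl]-2,8-dimethylundeca-2,8,10-trienoate
Conditions: Pd2(dba)3 (2.5 mol %), AsPh3 (20 mol %), NMP, rt → 40 °C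
Reagents that add atoms: none
Why: Stille coupling at zerovalent palladium proceeds with retention of alkene geometry, giving the diene with C9 outside and the C20 methyl inside.

Step 11
Reactants: 21 the trienoate
Product: 22 methyl (4S,5S,8S,9S,10R)-8-(tert-butyldimethylsilyloxy)-9-[3-(tert-butyldiphenylsilyloxy)propyl]-4,10-dimethyl-trans-octal-1-ene-4-carboxylate (labdane numbering; CO2Me cis to H5; C1=C2 alkene)
Conditions: Me2AlCl (1.5 equiv), CH2Cl2, −40 °C → rt
Reagents that add atoms: none
Why: Me2AlCl binds the ester carbonyl and the C10=C1–C2=C3 diene adds suprafacially across the C4=C5 enoate in a concerted, asynchronous [4+2] cycloaddition, the closest known type being the Lewis-acid-promoted type 1 intramolecular Diels–Alder reaction of deca-2,8,10-trienoates. Ring B closes through the C5–C10 bond as a six-membered ring over the four-atom tether C6–C9 held in a chair, and ring A closes through the C3–C4 bond as the new cyclohexene with its alkene at C1–C2. C4 follows from the E enoate geometry, which is carried over so that CO2Me ends cis to H5 (equatorial) and the C4 methyl axial. C5 and C10 follow from the ester-endo, tether-exo approach favoured by the aluminium-bound carbonyl, which places H5 trans to the C20 methyl (trans ring fusion). The absolute sense is set by C9: in the reacting chair the C9 chain and the C8 silyl ether are both equatorial and the C9–H bond lies near the plane of the C10=C1 bond, so the dienophile reaches only one diene face. The step needs endo over exo selectivity and this facial selectivity; activation at or below room temperature is chosen because the inside C20 methyl penalises the s-cis diene and heating would open a competing 1,5-hydrogen shift of that methyl.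

Step 12
Reactants: 22 the cycloadduct
Product: 23 methyl (4S,5S,8S,9S,10R)-8-(tert-butyldimethylsilyloxy)-9-[3-(tert-butyldiphenylsilyloxy)propyl]-4,10-dimethyl-trans-decalin-4-carboxylate
Conditions: H2 (1 atm), Pd/C (10%), EtOAc, rt
Reagents that add atoms: none
Why: Heterogeneous hydrogenation of the only C=C bond (C1–C2) creates no stereocentre, and silyl ethers are stable in ethyl acetate.

Step 13
Reactants: 23 the saturated bis-silyl ether
Product: 24 methyl (4S,5S,8S,9S,10R)-9-[3-(tert-butyldiphenylsilyloxy)propyl]-8-hydroxy-4,10-dimethyl-trans-decalin-4-carboxylate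
Conditions: HF·pyridine, THF–pyridine, 0 °C → rt
Reagents that add atoms: none
Why: Acidic fluoride cleaves the tert-butyldimethylsilyl ether faster than the bulkier and more acid-stable tert-butyldiphenylsilyl ether (selective desilylation).

Step 14
Reactants: 24 the C8 alcohol
Product: 25 methyl (4S,5S,9S,10R)-9-[3-(tert-butyldiphenylsilyloxy)propyl]-4,10-dimethyl-8-oxo-trans-decalin-4-carboxylate
Conditions: Dess–Martin periodinane, CH2Cl2, rt
Reagents that add atoms: none
Why: Dess–Martin oxidation of the secondary alcohol; the C9 side chain is already in the equatorial, thermodynamically preferred orientation next to the new ketone.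

Step 15
Reactants: 25 the C8 ketone
Product: 26 methyl (4S,5S,9R,10S)-9-[3-(tert-butyldiphenylsilyloxy)propyl]-4,10-dimethyl-8-methylene-trans-decalin-4-carboxylate
Conditions: Ph3PCH3Br, KOtBu, toluene, rt → 80 °C
Reagents that add atoms: methyltriphenylphosphonium bromide, C[P+](c1ccccc1)(c1ccccc1)c1ccccc1.[Br-]
Why: Wittig methylenation with excess ylide converts the hindered ketone into the 8(17)-alkene; the tertiary ester is inert and any enolisation at C9 returns the more stable equatorial isomer.

Step 16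
Reactants: 26 the silyl ether
Product: 27 methyl (4S,5S,9R,10S)-9-(3-hydroxypropyl)-4,10-dimethyl-8-methylene-trans-decalin-4-carboxylate
Conditions: TBAF, THF, 0 °C → rt
Reagents that add atoms: none
Why: Fluoride-mediated cleavage of the primary silyl ether; the hindered tertiary methyl ester is not affected.

Step 17
Reactants: 27 the primary alcohol
Product: 28 methyl (4S,5S,9R,10S)-4,10-dimethyl-8-methylene-9-(3-oxopropyl)-trans-decalin-4-carboxylate
Conditions: Dess–Martin periodinane, CH2Cl2, rt
Reagents that add atoms: none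
Why: Dess–Martin oxidation to the C13 aldehyde without touching the exocyclic alkene.

Step 18
Reactants: 28 the C13 aldehyde
Product: 29 methyl (4S,5S,9R,10S)-9-[(3RS)-3-hydroxypent-4-en-1-yl]-4,10-dimethyl-8-methylene-trans-decalin-4-carboxylate
Conditions: CH2=CHMgBr, THF, −78 °C
Reagents that add atoms: vinylmagnesium bromide, C=C[Mg]Br
Why: Grignard 1,2-addition to the aldehyde, far faster than attack on the neopentyl-type ester; the C13 configuration is irrelevant because it is oxidised next.

Step 19
Reactants: 29 the allylic alcohol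
Product: 30 methyl (4S,5S,9R,10S)-4,10-dimethyl-8-methylene-9-(3-oxopent-4-en-1-yl)-trans-decalin-4-carboxylate
Conditions: Dess–Martin periodinane, CH2Cl2, 0 °C → rt
Reagents that add atoms: none
Why: Dess–Martin oxidation of the allylic alcohol to the vinyl ketone under neutral conditions; the enone is used at once.

Step 20
Reactants: 30 the vinyl ketone
Product: 31 methyl (4S,5S,9R,10S)-4,10-dimethyl-8-methylene-9-{2-[(2RS)-2-vinyloxiran-2-yl]ethyl}-trans-decalin-4-carboxylate
Conditions: Me3S+ I−, n-BuLi, THF, −10 °C; then 30, −78 → 0 °C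
Reagents that add atoms: trimethylsulfonium iodide, C[S+](C)C.[I-]
Why: Corey–Chaykovsky epoxidation, in which the unstabilised sulfonium ylide adds kinetically to the carbonyl carbon and the betaine closes to the oxirane; both C13 epimers are acceptable because the next step is stereoconvergent.

Step 21
Reactants: 31 the vinyl epoxide
Product: 33 target CNP0167371.4 (4S,5S,9R,10S,13R; labdane numbering), via the C13 hydrogencarbonate monoester 32 (not isolated)
Conditions: Pd2(dba)3·CHCl3 (2.5 mol %), (S,S)-Trost naphthyl ligand N,N'-[(1S,2S)-cyclohexane-1,2-diyl]bis[2-(diphenylphosphino)-1-naphthamide] (7.5 mol %), Et3B (5 mol %), NaHCO3 (1.5 equiv), CH2Cl2–H2O, rt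
Reagents that add atoms: sodium hydrogencarbonate, [Na+].OC([O-])=O
Why: Palladium-catalysed dynamic kinetic asymmetric transformation, in which both epoxide epimers ionise to π-allylpalladium alkoxides that interconvert by π–σ–π isomerisation, the boron-bound alkoxide steers hydrogencarbonate to the substituted terminus, the ligand selects the face that gives 13R, and the carbonate monoester loses CO2 to give the diol.

**Compound list**
1 | δ-valerolactone | O=C1CCCCO1 | starting material
2 | sodium 5-hydroxypentanoate | [Na+].[O-]C(=O)CCCCO | intermediate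
3 | tert-butyldiphenylsilyl 5-(tert-butyldiphenylsilyloxy)pentanoate | CC(C)(C)[Si](OCCCCC(=O)O[Si](c1ccccc1)(c1ccccc1)C(C)(C)C)(c1ccccc1)c1ccccc1 | intermediate
4 | 5-(tert-butyldiphenylsilyloxy)pentanoic acid | OC(=O)CCCCO[Si](c1ccccc1)(c1ccccc1)C(C)(C)C | intermediate
5 | (R)-4-benzyl-2-oxazolidinone | C1[C@H](NC(=O)O1)Cc2ccccc2 | starting material
6 | 5-(tert-butyldiphenylsilyloxy)pentanoic pivalic anhydride | CC(C)(C)C(=O)OC(=O)CCCCO[Si](c1ccccc1)(c1ccccc1)C(C)(C)C | intermediate
7 | (R)-4-benzyl-3-[5-(tert-butyldiphenylsilyloxy)pentanoyl]oxazolidin-2-one | O=C(CCCCO[Si](c1ccccc1)(c1ccccc1)C(C)(C)C)N1[C@H](Cc2ccccc2)COC1=O | intermediate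
8 | pent-4-enal | C=CCCC=O | starting material
9 | Z dibutylboron enolate of 7 | CCCCB(CCCC)O/C(N1[C@H](Cc2ccccc2)COC1=O)=C\CCCO[Si](c1ccccc1)(c1ccccc1)C(C)(C)C | intermediate
10 | dibutylboron aldolate of 11 | C=CCC[C@H](OB(CCCC)CCCC)[C@@H](CCCO[Si](c1ccccc1)(c1ccccc1)C(C)(C)C)C(=O)N1[C@H](Cc2ccccc2)COC1=O | intermediate
11 | (R)-4-benzyl-3-[(2R,3S)-2-[3-(tert-butyldiphenylsilyloxy)propyl]-3-hydroxyhept-6-enoyl]oxazolidin-2-one | C=CCC[C@H](O)[C@@H](CCCO[Si](c1ccccc1)(c1ccccc1)C(C)(C)C)C(=O)N1[C@H](Cc2ccccc2)COC1=O | intermediate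
12 | (R)-4-benzyl-3-[(2R,3S)-3-(tert-butyldimethylsilyloxy)-2-[3-(tert-butyldiphenylsilyloxy)propyl]hept-6-enoyl]oxazolidin-2-one | C=CCC[C@H](O[Si](C)(C)C(C)(C)C)[C@@H](CCCO[Si](c1ccccc1)(c1ccccc1)C(C)(C)C)C(=O)N1[C@H](Cc2ccccc2)COC1=O | intermediate
13 | (2S,3S)-3-(tert-butyldimethylsilyloxy)-2-[3-(tert-butyldiphenylsilyloxy)propyl]hept-6-en-1-ol | C=CCC[C@H](O[Si](C)(C)C(C)(C)C)[C@@H](CCCO[Si](c1ccccc1)(c1ccccc1)C(C)(C)C)CO | intermediate
14 | (2R,3S)-3-(tert-butyldimethylsilyloxy)-2-[3-(tert-butyldiphenylsilyloxy)propyl]hept-6-enal | C=CCC[C@H](O[Si](C)(C)C(C)(C)C)[C@@H](CCCO[Si](c1ccccc1)(c1ccccc1)C(C)(C)C)C=O | intermediate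
15 | tert-butyl{[(4S,5S)-5-(tert-butyldimethylsilyloxy)-4-ethynylnon-8-en-1-yl]oxy}diphenylsilane | C=CCC[C@H](O[Si](C)(C)C(C)(C)C)[C@@H](CCCO[Si](c1ccccc1)(c1ccccc1)C(C)(C)C)C#C | intermediate
16 | E alkenyldimethylalane from 15 (CH3 on C10, AlMe2 on C1) | C=CCC[C@H](O[Si](C)(C)C(C)(C)C)[C@@H](CCCO[Si](c1ccccc1)(c1ccccc1)C(C)(C)C)/C(C)=C/[Al](C)C | intermediate
17 | tert-butyl{[(4S,5S)-5-(tert-butyldimethylsilyloxy)-4-[(E)-1-iodoprop-1-en-2-yl]non-8-en-1-yl]oxy}diphenylsilane | C=CCC[C@H](O[Si](C)(C)C(C)(C)C)[C@@H](CCCO[Si](c1ccccc1)(c1ccccc1)C(C)(C)C)/C(C)=C/I | intermediate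
18 | methyl methacrylate | C=C(C)C(=O)OC | starting material
19 | methyl (2E,6S,7S,8E)-6-(tert-butyldimethylsilyloxy)-7-[3-(tert-butyldiphenylsilyloxy)propyl]-9-iodo-2,8-dimethylnona-2,8-dienoate | COC(=O)/C(C)=C/CC[C@H](O[Si](C)(C)C(C)(C)C)[C@@H](CCCO[Si](c1ccccc1)(c1ccccc1)C(C)(C)C)/C(C)=C/I | intermediate
20 | tributyl(vinyl)stannane | CCCC[Sn](CCCC)(CCCC)C=C | starting material
21 | methyl (2E,6S,7S,8E)-6-(tert-butyldimethylsilyloxy)-7-[3-(tert-butyldiphenylsilyloxy)propyl]-2,8-dimethylundeca-2,8,10-trienoate (Diels–Alder precursor) | COC(=O)/C(C)=C/CC[C@H](O[Si](C)(C)C(C)(C)C)[C@@H](CCCO[Si](c1ccccc1)(c1ccccc1)C(C)(C)C)/C(C)=C/C=C | intermediate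
22 | trans-fused octalin ester, (4S,5S,8S,9S,10R), C1=C2 alkene, C8 OTBS and C9 3-(TBDPSO)propyl equatorial, CO2Me cis to H5 | CC(C)(C)[Si](c1ccccc1)(c1ccccc1)OCCC[C@@H]1[C@@H](O[Si](C)(C)C(C)(C)C)CC[C@H]2[C@@]1(C)C=CC[C@]2(C)C(=O)OC | intermediate
23 | 1,2-dihydro derivative of 22, (4S,5S,8S,9S,10R) | CC(C)(C)[Si](c1ccccc1)(c1ccccc1)OCCC[C@@H]1[C@@H](O[Si](C)(C)C(C)(C)C)CC[C@H]2[C@@]1(C)CCC[C@]2(C)C(=O)OC | intermediate
24 | C8 alcohol, (4S,5S,8S,9S,10R) | CC(C)(C)[Si](c1ccccc1)(c1ccccc1)OCCC[C@@H]1[C@@H](O)CC[C@H]2[C@@]1(C)CCC[C@]2(C)C(=O)OC | intermediate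
25 | C8 ketone, (4S,5S,9S,10R) | CC(C)(C)[Si](c1ccccc1)(c1ccccc1)OCCC[C@@H]1C(=O)CC[C@H]2[C@@]1(C)CCC[C@]2(C)C(=O)OC | intermediate
26 | 8(17)-methylene silyl ether, (4S,5S,9R,10S) | CC(C)(C)[Si](c1ccccc1)(c1ccccc1)OCCC[C@@H]1C(=C)CC[C@H]2[C@@]1(C)CCC[C@]2(C)C(=O)OC | intermediate
27 | C13 primary alcohol, (4S,5S,9R,10S) | OCCC[C@@H]1C(=C)CC[C@H]2[C@@]1(C)CCC[C@]2(C)C(=O)OC | intermediate
28 | C13 aldehyde, (4S,5S,9R,10S) | O=CCC[C@@H]1C(=C)CC[C@H]2[C@@]1(C)CCC[C@]2(C)C(=O)OC | intermediate
29 | C13 allylic alcohol, both C13 epimers | C=CC(O)CC[C@@H]1C(=C)CC[C@H]2[C@@]1(C)CCC[C@]2(C)C(=O)OC | intermediate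
30 | C13 vinyl ketone | C=CC(=O)CC[C@@H]1C(=C)CC[C@H]2[C@@]1(C)CCC[C@]2(C)C(=O)OC | intermediate
31 | 13,16-epoxide (2-alkyl-2-vinyloxirane), both C13 epimers | C=CC1(CO1)CC[C@@H]1C(=C)CC[C@H]2[C@@]1(C)CCC[C@]2(C)C(=O)OC | intermediate
32 | (13R)-16-hydroxy-13-yl hydrogencarbonate | C=C[C@@](OC(=O)O)(CO)CC[C@@H]1C(=C)CC[C@H]2[C@@]1(C)CCC[C@]2(C)C(=O)OC | intermediate
33 | CNP0167371.4, methyl ester on C4 (cis to H5), 8(17)-methylene, side chain CH2CH2C(OH)(CH2OH)CH=CH2, (4S,5S,9R,10S,13R) | C=C[C@@](O)(CO)CC[C@@H]1C(=C)CC[C@H]2[C@@]1(C)CCC[C@]2(C)C(=O)OC | target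

**Totals and risk**
Total step count: 21. Longest linear sequence: 21 steps (from δ-valerolactone 1 to 33).

Steps most likely to fail:

1. Step 11 (cycloaddition). The inside C20 methyl and the two fully substituted bond-forming carbons may make the ester too slow a dienophile, so that the acid-sensitive diene decomposes first, or endo selectivity may erode and give cis-fused material. Fallback, setting out from 21 and returning at 22: the dienophile is made more reactive by changing its oxidation state. DIBAL-H (CH2Cl2, −78 °C) should give the (2E,8E)-trienol F1, MnO2 (CH2Cl2, rt) the (2E,8E)-trienal F2, and Me2AlCl (CH2Cl2, −78 → −20 °C) should then close both rings through the aldehyde-endo transition state to the octalin aldehyde F3. Pinnick oxidation (NaClO2, NaH2PO4, 2-methyl-2-butene, tBuOH–H2O) should give the octalin carboxylic acid F4, and TMSCHN2 (MeOH–toluene) should return ester 22.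

2. Step 21 (C13 stereocentre). Facial discrimination at the fully substituted allyl terminus may be insufficient, or the π-allyl complex may be captured at the primary terminus or collapse to a dienol. Fallback, setting out from 31 and returning at 33: the oxygen is delivered as a boron-bound neutral alcohol instead of a carbonate anion. Pd2(dba)3·CHCl3, the same ligand, catalytic Et3B and 4-methoxybenzyl alcohol in CH2Cl2 should give the (13R) tertiary 4-methoxybenzyl ether F5, and DDQ (CH2Cl2–pH 7 buffer) should unmask 33.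

3. Step 20 (epoxidation of the vinyl ketone). The basic ylide may add in conjugate fashion, enolise C12 or polymerise the enone. Fallback, setting out from 28 and returning at 31, avoiding the enone altogether: chloromethyllithium (ICH2Cl, MeLi·LiBr, THF, −78 °C) should give the C13 chlorohydrin F6, Dess–Martin oxidation the chloromethyl ketone F7, and vinylmagnesium bromide (THF, −78 °C) the tertiary vinyl chlorohydrin F8, which K2CO3 in MeOH should close to epoxide 31.

**Further compounds**
F1 | step 11 | (2E,6S,7S,8E)-6-(tert-butyldimethylsilyloxy)-7-[3-(tert-butyldiphenylsilyloxy)propyl]-2,8-dimethylundeca-2,8,10-trien-1-ol | OC/C(C)=C/CC[C@H](O[Si](C)(C)C(C)(C)C)[C@@H](CCCO[Si](c1ccccc1)(c1ccccc1)C(C)(C)C)/C(C)=C/C=C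
F2 | step 11 | (2E,6S,7S,8E)-6-(tert-butyldimethylsilyloxy)-7-[3-(tert-butyldiphenylsilyloxy)propyl]-2,8-dimethylundeca-2,8,10-trienal | O=C/C(C)=C/CC[C@H](O[Si](C)(C)C(C)(C)C)[C@@H](CCCO[Si](c1ccccc1)(c1ccccc1)C(C)(C)C)/C(C)=C/C=C
F3 | step 11 | trans-fused octalin aldehyde (C4 formyl analogue of 22) | CC(C)(C)[Si](c1ccccc1)(c1ccccc1)OCCC[C@@H]1[C@@H](O[Si](C)(C)C(C)(C)C)CC[C@H]2[C@@]1(C)C=CC[C@]2(C)C=O
F4 | step 11 | trans-fused octalin carboxylic acid (C4 acid analogue of 22) | CC(C)(C)[Si](c1ccccc1)(c1ccccc1)OCCC[C@@H]1[C@@H](O[Si](C)(C)C(C)(C)C)CC[C@H]2[C@@]1(C)C=CC[C@]2(C)C(=O)O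
F5 | step 21 | (13R)-13-O-(4-methoxybenzyl) ether of 33 | C=C[C@@](OCc1ccc(OC)cc1)(CO)CC[C@@H]1C(=C)CC[C@H]2[C@@]1(C)CCC[C@]2(C)C(=O)OC
F6 | step 20 | C13 chlorohydrin (16-chloro-13-hydroxy, both epimers) | ClCC(O)CC[C@@H]1C(=C)CC[C@H]2[C@@]1(C)CCC[C@]2(C)C(=O)OC
F7 | step 20 | C13 chloromethyl ketone | ClCC(=O)CC[C@@H]1C(=C)CC[C@H]2[C@@]1(C)CCC[C@]2(C)C(=O)OC
F8 | step 20 | 16-chloro-13-hydroxy-13-vinyl chlorohydrin (both epimers) | C=CC(O)(CCl)CC[C@@H]1C(=C)CC[C@H]2[C@@]1(C)CCC[C@]2(C)C(=O)OC
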